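## Analysis of the target

Selaginellin is a para-quinone methide (a fuchsone). It is a cyclohexa-2,5-dienone whose C4 is doubly bonded to a carbon that also carries a 4-hydroxyphenyl group and the benzene ring A. Ring A has four contiguous substituents: the diarylmethylene carbon on C1, a 4-hydroxyphenyl group on C2, a hydroxymethyl group on C5 and a (4-hydroxyphenyl)ethynyl group on C6. Only C3 and C4 carry hydrogen. There is no stereocentre, and the exocyclic double bond is not stereogenic because the dienone ring is symmetrical. The sensitive parts are the electrophilic quinone methide (in acid it equilibrates with a triarylmethyl cation), three free phenols, a benzylic alcohol ortho to an alkyne, and the electron-rich diarylalkyne. The difficulty is ring A: an sp2 carbon on C1 and an sp carbon on C6 must be set ortho to each other, and each is flanked by a further substituent, so every bond to C1 and C6 is made at a doubly ortho-substituted position. The route rests on one feature: in the ketone that precedes the quinone methide, the aroyl group on C1 and the arylethynyl group on C6 together hold the atoms C3(aryl)=C2(aryl)–C1(=O) of a 2,3-diarylindenone fused to ring A at C1–C6. Both 4-oxyphenyl groups and the three carbons between them can therefore come from one symmetrical diarylalkyne in a single annulation.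

## Retrosynthetic reasoning

**Quinone methide.** The target 25 is taken back to the fully protected triarylcarbinol 23. The quinone methide is the most reactive group and is unveiled last: acid removes all acetal protecting groups, and the carbinol base 24 loses water once two para-hydroxyphenyl groups sit on the carbinol carbon.

**Third aryl group.** The bond between the carbinol carbon and one of its two identical 4-oxyphenyl groups is cut. This leads to the diaryl ketone 21 and the aryllithium 22, which comes from the aryl iodide 12. Ketone 21 has no α-hydrogen, so only 1,2-addition is possible.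

**Ring scission.** In 21 the carbonyl carbon on ring A C1 and the distal alkyne carbon on C6 are reconnected. This is the retron of an epoxy ketone fragmentation and leads through the azoalkene 20 and the tosylhydrazone 19 to the indenone epoxide 18. The cut is placed here because it turns two different ortho substituents into one fused five-membered ring. The forward reaction has to break indenone C2–C3 and turn C1–C2 into the triple bond.

**Epoxide.** 18 comes from the indenone 17 by nucleophilic epoxidation of the enone. The cis ring fusion is the only possible geometry, and the two stereocentres disappear again in the scission.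

**Annulation.** In 17 the bond from ring A to indenone C3 and the bond from the carbonyl carbon to indenone C2 are cut. This gives the 2-bromobenzaldehyde 10 and the symmetrical alkyne 16. Two skeletal bonds and the ring are made in one step. The symmetry of 16 and the fixed ortho relation of bromine and formyl group in 10 leave no regiochemical question.

**Alkyne partner.** 16 is cut at both aryl–alkyne bonds to two molecules of 12 and trimethylsilylacetylene 13. 12 is the methoxymethyl ether of 4-iodophenol 11 and serves a second time as the source of 22.

**Bromoaldehyde.** The formyl group of 10 is traced to the iodine of 8 through the arylmagnesium 9, because iodine–magnesium exchange is far faster than bromine–magnesium exchange. Introducing the bromine last by directed lithiation next to the aldehyde carbon was not chosen. It would have to compete with deprotonation of the benzylic ether CH2, which is ortho to the same directing group, and the position is hindered. The bromine is therefore carried from the start.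

**Back to the benzoate.** 8 is the methoxymethyl ether of alcohol 7, and 7 is the reduction product of ester 6. The iodine of 6 is placed through the arylmagnesium 5 by deprotonation of 4 at the one C–H that lies between the ester and the bromine. 4 is the protected form of phenol 3. The biaryl bond of 3 is cut to methyl 3-bromo-4-iodobenzoate 1 and 4-hydroxyphenylboronic acid 2; the coupling has to take place at C–I and leave C–Br untouched.

## Alternatives that were turned down

**Alternative 1:** Ring A is built by a [4+2] cycloaddition. The diene A2 supplies ring A C1–C4, with the diarylmethyl group on C1 and the silyloxy group on C2. The diynoate A3 supplies C5 and C6.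
- Forward key step: the diene adds to the ester-activated triple bond, the methoxy group is eliminated, and the 4-hydroxybenzoate A1 results.
- For it: the route is convergent. The push-pull polarisation should direct the benzhydryl-bearing diene terminus to the alkynyl-bearing carbon. C1 arrives at the triarylmethane oxidation level, so no cation or quinone methide exists until a final oxidation.
- Against it: the bond-forming diene terminus carries the bulky diarylmethyl group and must bond next to the alkynyl-substituted carbon. Only the Z silyl enol ether can reach the reactive conformation. The second triple bond of A3 can compete.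
- After A1 the C2 hydroxyl still has to become an aryl group (triflate, Suzuki coupling) at a position flanked by the benzhydryl group, followed by ester reduction, deprotection and oxidation.
- Comparison: Alternative 1 is stronger in that it avoids the acid-labile carbinol and builds ring A without a transition metal. The chosen route has every aryl–ring A bond in place at the annulation and needs four steps after its key step, where Alternative 1 needs five or more.

**Alternative 2:** Ring A C5–C6 and C1–C2 are cut, leading to the ester-tethered triyne A5.
- Forward key step: thermal hexadehydro-Diels–Alder cyclization gives a lactone-fused aryne at C3–C4, which takes two hydrogens from a saturated hydrocarbon solvent to give the phthalide A4.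
- For it: all six ring carbons and four substituents are set in one metal-free step. The carbinol carbon with two aryl groups is already present, and the lactone tells C5 from C6.
- Against it: the lactone carbonyl on C6 must still become the arylalkyne (partial reduction, one-carbon homologation, Sonogashira coupling) next to the hindered tertiary silyl ether. A5 needs an unsymmetrical 1,3-diyne and esterification with a hindered propiolic acid. The cyclization must bring an aryl group and the silyloxy-diarylmethyl group ortho to each other, and aryne capture by the acetal oxygens or arenes competes with the hydrogen transfer.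
- Comparison: Alternative 2 is stronger in ring-construction economy. The chosen route starts from an intact benzene ring, brings the alkyne carbons in with their aryl group, and is shorter after the key step.

**Alternative 3:** Ring A stays intact, and the C1–C(acyl) and C6–C(sp) bonds are cut. The pieces are the aryl iodide A7, the aroyl anhydride A8 and the terminal alkyne 15.
- Forward key step: a Catellani reaction. Palladium inserts into C6–I and the strained-alkene relay carries it to C1–H. Acylation by A8 and ipso alkynylation by 15 then give the chloro ketone A6. A Suzuki coupling at C2–Cl would converge on ketone 21.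
- For it: this is the shortest path to 21 (about four steps) with no temporary ring. On step count and convergence it is stronger than the chosen route.
- Against it: the C1–H to be palladated is flanked by the C2 chlorine, and a substituent next to the reacting C–H is the known weak point of this relay. Direct Sonogashira coupling of A7 with 15 can occur before the relay. The acyl/alkynyl three-component pairing is demanding. The later Suzuki coupling is at a chloride flanked by an aroyl group.
- Comparison: the chosen route offers an annulation with close precedent for diarylalkynes and no regiochemical or three-component selectivity problem. It pays for this with a temporary ring and one untested scission.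

Key step: step 9

## Route

**Step 1**
Reactants: 1 methyl 3-bromo-4-iodobenzoate; 2 4-hydroxyphenylboronic acid
Product: 3 methyl 2-bromo-4'-hydroxybiphenyl-4-carboxylate
Conditions: Pd(PPh3)4 (3 mol%), Na2CO3 (2 M aq), DME, 70 °C
Reagents that add atoms: none
Why: Suzuki–Miyaura coupling; zerovalent palladium inserts much faster into the C–I bond (weaker, para to the ester) than into the neighbouring C–Br bond, so the bromine needed for the annulation is kept.

**Step 2**
Reactants: 3 methyl 2-bromo-4'-hydroxybiphenyl-4-carboxylate
Product: 4 methyl 2-bromo-4'-(methoxymethoxy)biphenyl-4-carboxylate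
Conditions: MOMCl, i-Pr2NEt, CH2Cl2, 0 °C to rt
Reagents that add atoms: chloromethyl methyl ether, COCCl
Why: O-alkylation of the phenol to its methoxymethyl ether; the phenol must be masked before the iodine quench of step 3 and the organometallic steps, and ester and aryl bromide are inert.

**Step 3**
Reactants: 4 methyl 2-bromo-4'-(methoxymethoxy)biphenyl-4-carboxylate
Product: 6 methyl 2-bromo-3-iodo-4'-(methoxymethoxy)biphenyl-4-carboxylate, via arylmagnesium chloride 5 (not isolated)
Conditions: TMPMgCl·LiCl (1.2 equiv), THF, 0 °C; then I2, –20 °C to rt
Reagents that add atoms: iodine, II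
Why: Directed magnesiation with the hindered amide base; the C3–H lies between the ester, which binds the base, and the bromine, which acidifies it, so it should be removed in preference to C5–H. The arylmagnesium 5 tolerates ester and bromide at 0 °C and is iodinated by I2.

**Step 4**
Reactants: 6 methyl 2-bromo-3-iodo-4'-(methoxymethoxy)biphenyl-4-carboxylate
Product: 7 [2-bromo-3-iodo-4'-(methoxymethoxy)biphenyl-4-yl]methanol
Conditions: i-Bu2AlH (2.5 equiv), CH2Cl2, –78 to 0 °C; aq potassium sodium tartrate
Reagents that add atoms: none
Why: Hydride reduction of the ester to the primary alcohol; aryl halides and the aryl methoxymethyl ether are inert at low temperature.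

**Step 5**
Reactants: 7 [2-bromo-3-iodo-4'-(methoxymethoxy)biphenyl-4-yl]methanol
Product: 8 2-bromo-3-iodo-4'-(methoxymethoxy)-4-[(methoxymethoxy)methyl]biphenyl
Conditions: MOMCl, i-Pr2NEt, CH2Cl2, 0 °C to rt
Reagents that add atoms: chloromethyl methyl ether, COCCl
Why: Methoxymethyl ether formation at the benzylic alcohol, which must be protected before the Grignard, peroxide and aryllithium steps; the group is stable to base and cleaved only in the last step.

**Step 6**
Reactants: 8 2-bromo-3-iodo-4'-(methoxymethoxy)-4-[(methoxymethoxy)methyl]biphenyl
Product: 10 2-bromo-4'-(methoxymethoxy)-4-[(methoxymethoxy)methyl]biphenyl-3-carbaldehyde, via arylmagnesium chloride 9 (not isolated)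
Conditions: iPrMgCl·LiCl (1.1 equiv), THF, –40 °C; then DMF, –40 to 0 °C; aq NH4Cl
Reagents that add atoms: N,N-dimethylformamide, CN(C)C=O
Why: Iodine–magnesium exchange is far faster at C–I than at C–Br; the Grignard 9 is held at –40 °C so that it does not lose MgBrCl to an aryne, and is formylated by DMF (Bouveault-type formylation).

**Step 7**
Reactants: 11 4-iodophenol
Product: 12 1-iodo-4-(methoxymethoxy)benzene
Conditions: MOMCl, i-Pr2NEt, CH2Cl2, 0 °C to rt
Reagents that add atoms: chloromethyl methyl ether, COCCl
Why: Methoxymethyl ether formation at the phenol; 12 serves as the source of both aryl groups of the alkyne and, in step 12, of the aryllithium.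

**Step 8**
Reactants: 12 1-iodo-4-(methoxymethoxy)benzene (2 equiv); 13 trimethylsilylacetylene
Product: 16 bis[4-(methoxymethoxy)phenyl]acetylene, via silylated arylacetylene 14 (not isolated), via terminal arylacetylene 15 (not isolated)
Conditions: 13 (0.5 equiv), PdCl2(PPh3)2 (6 mol%), CuI (10 mol%), DBU (6 equiv), H2O (0.4 equiv), MeCN, rt to 60 °C
Reagents that add atoms: none
Why: One-pot double Sonogashira coupling; the first coupling gives 14, DBU and water remove the silyl group to give 15, and 15 couples with a second molecule of 12.

**Step 9**
Reactants: 10 2-bromo-4'-(methoxymethoxy)-4-[(methoxymethoxy)methyl]biphenyl-3-carbaldehyde; 16 bis[4-(methoxymethoxy)phenyl]acetylene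
Product: 17 2,3,4-tris[4-(methoxymethoxy)phenyl]-7-[(methoxymethoxy)methyl]-1H-inden-1-one
Conditions: Pd(OAc)2 (5 mol%), NaOAc (4 equiv), n-Bu4NCl (1 equiv), 16 (2 equiv), DMF, 100 °C
Reagents that add atoms: none
Why: Zerovalent palladium, formed from Pd(OAc)2 in DMF, inserts into the C2–Br bond of 10 (biphenyl numbering), which the ortho formyl group activates; the arylpalladium bromide adds syn across the triple bond of 16, so that C2 is bonded to one alkyne carbon and palladium sits on the other, cis to ring A. This vinylpalladium carbon then attacks the neighbouring aldehyde carbon (a 5-exo-trig closure onto C=O) to give a palladium indenyl alkoxide, and β-hydride elimination of the former formyl hydrogen releases the indenone and HPdBr, which NaOAc returns to zerovalent palladium. The closest known reaction type is the Larock indenone synthesis of 2-bromo- or 2-iodobenzaldehydes with diarylalkynes under the same ligand-free conditions. No stereocentre is formed. Regiochemistry is not an issue because 16 is symmetrical and the bromo and formyl groups are fixed ortho to each other. The selectivity needed is chemoselectivity of the vinylpalladium intermediate: addition to the aldehyde must win over a second alkyne insertion and over palladation of an ortho C–H of the C1 aryl ring, which would lead to a phenanthrene; the formyl group lies in the plane of ring A next to the metal and can bind it through oxygen, whereas the C1 aryl ring is twisted out of plane and its ortho C–H is not activated by the para oxygen. Excess 16 and chloride from n-Bu4NCl are there to keep the catalyst in solution at 100 °C.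

**Step 10**
Reactants: 17 2,3,4-tris[4-(methoxymethoxy)phenyl]-7-[(methoxymethoxy)methyl]-1H-inden-1-one
Product: 18 2,3-epoxy-2,3,4-tris[4-(methoxymethoxy)phenyl]-7-[(methoxymethoxy)methyl]-2,3-dihydro-1H-inden-1-one (racemic, cis-fused)
Conditions: H2O2 (30% aq), NaOH (aq), THF/MeOH, 0 °C to rt, dark
Reagents that add atoms: hydrogen peroxide, OO
Why: Weitz–Scheffer nucleophilic epoxidation; hydroperoxide adds to C3 of the enone and the enolate closes onto oxygen. The cis ring fusion is the only geometry open to the five-membered ring, so the two new stereocentres (C2, C3) have a fixed relative configuration; the product is racemic and both centres are destroyed in step 11.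

**Step 11**
Reactants: 18 2,3-epoxy-2,3,4-tris[4-(methoxymethoxy)phenyl]-7-[(methoxymethoxy)methyl]-2,3-dihydro-1H-inden-1-one
Product: 21 [4'-(methoxymethoxy)-4-[(methoxymethoxy)methyl]-3-{[4-(methoxymethoxy)phenyl]ethynyl}biphenyl-2-yl][4-(methoxymethoxy)phenyl]methanone, via epoxy ketone tosylhydrazone 19 (not isolated), via hydroxy azoalkene 20 (not isolated)
Conditions: TsNHNH2 (1.2 equiv), CH2Cl2/AcOH (2:1), –20 °C to rt
Reagents that add atoms: none
Why: Proposed new method: the ketone condenses with TsNHNH2 to 19; loss of the N–H proton opens the epoxide at C2–O to the azoalkene 20, in which the C2–C3 bond lies anti to the C1–N bond across C1=C2; a Grob-type fragmentation then breaks C2–C3, expels N2 and p-toluenesulfinate, and leaves the C1≡C2 triple bond on C7a and the diaryl ketone on C3a (indenone numbering); the closest known reaction type is the Eschenmoser–Tanabe fragmentation of cyclopentenone and cyclohexenone epoxides, which has not been shown for a benzo-fused 2,3-diaryl epoxy ketone.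

**Step 12**
Reactants: 21 [4'-(methoxymethoxy)-4-[(methoxymethoxy)methyl]-3-{[4-(methoxymethoxy)phenyl]ethynyl}biphenyl-2-yl][4-(methoxymethoxy)phenyl]methanone; 12 1-iodo-4-(methoxymethoxy)benzene
Product: 23 [4'-(methoxymethoxy)-4-[(methoxymethoxy)methyl]-3-{[4-(methoxymethoxy)phenyl]ethynyl}biphenyl-2-yl]bis[4-(methoxymethoxy)phenyl]methanol, via 4-(methoxymethoxy)phenyllithium 22 (not isolated)
Conditions: 12 (2.2 equiv), n-BuLi (2.1 equiv), THF, –78 °C; then 21, –78 to –20 °C; aq NH4Cl
Reagents that add atoms: none
Why: Iodine–lithium exchange gives 22, which adds 1,2 to the diaryl ketone; 21 has no α-hydrogen, so addition is the only path, and the cold quench is there to keep the alkoxide from attacking the ortho alkyne.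

**Step 13**
Reactants: 23 [4'-(methoxymethoxy)-4-[(methoxymethoxy)methyl]-3-{[4-(methoxymethoxy)phenyl]ethynyl}biphenyl-2-yl]bis[4-(methoxymethoxy)phenyl]methanol
Product: 25 selaginellin, via deprotected triarylcarbinol 24 (not isolated)
Conditions: HCl (3 M aq), MeOH/THF, 45 °C; then aq NaHCO3 to pH 6–7
Reagents that add atoms: none
Why: Acid-catalysed acetal exchange with methanol removes all five methoxymethyl groups; the carbinol base 24 ionises to a triarylmethyl cation stabilised by two para-hydroxyphenyl groups and, on neutralisation, loses a phenolic proton to give the quinone methide (fuchsone formation). No stereocentre is involved.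

## Compound list

1 | methyl 3-bromo-4-iodobenzoate | COC(=O)c1ccc(I)c(Br)c1 | starting material
2 | 4-hydroxyphenylboronic acid | OB(O)c1ccc(O)cc1 | starting material
3 | methyl 2-bromo-4'-hydroxybiphenyl-4-carboxylate | COC(=O)c1ccc(-c2ccc(O)cc2)c(Br)c1 | intermediate
4 | methyl 2-bromo-4'-(methoxymethoxy)biphenyl-4-carboxylate | COC(=O)c1ccc(-c2ccc(OCOC)cc2)c(Br)c1 | intermediate
5 | [2-bromo-4-(methoxycarbonyl)-4'-(methoxymethoxy)biphenyl-3-yl]magnesium chloride | COC(=O)c1ccc(-c2ccc(OCOC)cc2)c(Br)c1[Mg]Cl | intermediate
6 | methyl 2-bromo-3-iodo-4'-(methoxymethoxy)biphenyl-4-carboxylate | COC(=O)c1ccc(-c2ccc(OCOC)cc2)c(Br)c1I | intermediate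
7 | [2-bromo-3-iodo-4'-(methoxymethoxy)biphenyl-4-yl]methanol | OCc1ccc(-c2ccc(OCOC)cc2)c(Br)c1I | intermediate
8 | 2-bromo-3-iodo-4'-(methoxymethoxy)-4-[(methoxymethoxy)methyl]biphenyl | COCOCc1ccc(-c2ccc(OCOC)cc2)c(Br)c1I | intermediate
9 | {2-bromo-4'-(methoxymethoxy)-4-[(methoxymethoxy)methyl]biphenyl-3-yl}magnesium chloride | COCOCc1ccc(-c2ccc(OCOC)cc2)c(Br)c1[Mg]Cl | intermediate
10 | 2-bromo-4'-(methoxymethoxy)-4-[(methoxymethoxy)methyl]biphenyl-3-carbaldehyde | COCOCc1ccc(-c2ccc(OCOC)cc2)c(Br)c1C=O | intermediate
11 | 4-iodophenol | Oc1ccc(I)cc1 | starting material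
12 | 1-iodo-4-(methoxymethoxy)benzene | COCOc1ccc(I)cc1 | intermediate
13 | trimethylsilylacetylene | C#C[Si](C)(C)C | starting material
14 | {[4-(methoxymethoxy)phenyl]ethynyl}trimethylsilane | COCOc1ccc(cc1)C#C[Si](C)(C)C | intermediate
15 | 1-ethynyl-4-(methoxymethoxy)benzene | COCOc1ccc(cc1)C#C | intermediate
16 | bis[4-(methoxymethoxy)phenyl]acetylene | COCOc1ccc(cc1)C#Cc1ccc(OCOC)cc1 | intermediate
17 | 2,3,4-tris[4-(methoxymethoxy)phenyl]-7-[(methoxymethoxy)methyl]-1H-inden-1-one | O=C1C(c2ccc(OCOC)cc2)=C(c2ccc(OCOC)cc2)c2c(-c3ccc(OCOC)cc3)ccc(COCOC)c12 | intermediate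
18 | 2,3-epoxy-2,3,4-tris[4-(methoxymethoxy)phenyl]-7-[(methoxymethoxy)methyl]-2,3-dihydro-1H-inden-1-one (racemic, cis-fused; one enantiomer drawn) | O=C1c2c(COCOC)ccc(-c3ccc(OCOC)cc3)c2[C@@]2(c3ccc(OCOC)cc3)O[C@@]12c1ccc(OCOC)cc1 | intermediate
19 | p-toluenesulfonylhydrazone of 18 (racemic, one enantiomer drawn; C=N geometry not defined) | Cc1ccc(cc1)S(=O)(=O)NN=C1c2c(COCOC)ccc(-c3ccc(OCOC)cc3)c2[C@@]2(c3ccc(OCOC)cc3)O[C@@]12c1ccc(OCOC)cc1 | intermediate
20 | 2,3,4-tris[4-(methoxymethoxy)phenyl]-7-[(methoxymethoxy)methyl]-1-[(E)-(4-methylphenyl)sulfonyldiazenyl]-3H-inden-3-ol (indenone numbering kept; racemic) | Cc1ccc(cc1)S(=O)(=O)/N=N/C1=C(c2ccc(OCOC)cc2)C(O)(c2ccc(OCOC)cc2)c2c(-c3ccc(OCOC)cc3)ccc(COCOC)c12 | intermediate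
21 | [4'-(methoxymethoxy)-4-[(methoxymethoxy)methyl]-3-{[4-(methoxymethoxy)phenyl]ethynyl}biphenyl-2-yl][4-(methoxymethoxy)phenyl]methanone | O=C(c1ccc(OCOC)cc1)c1c(-c2ccc(OCOC)cc2)ccc(COCOC)c1C#Cc1ccc(OCOC)cc1 | intermediate
22 | 4-(methoxymethoxy)phenyllithium | [Li]c1ccc(OCOC)cc1 | intermediate
23 | [4'-(methoxymethoxy)-4-[(methoxymethoxy)methyl]-3-{[4-(methoxymethoxy)phenyl]ethynyl}biphenyl-2-yl]bis[4-(methoxymethoxy)phenyl]methanol | OC(c1ccc(OCOC)cc1)(c1ccc(OCOC)cc1)c1c(-c2ccc(OCOC)cc2)ccc(COCOC)c1C#Cc1ccc(OCOC)cc1 | intermediate
24 | [4'-hydroxy-4-(hydroxymethyl)-3-[(4-hydroxyphenyl)ethynyl]biphenyl-2-yl]bis(4-hydroxyphenyl)methanol | OC(c1ccc(O)cc1)(c1ccc(O)cc1)c1c(-c2ccc(O)cc2)ccc(CO)c1C#Cc1ccc(O)cc1 | intermediate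
25 | selaginellin | O=C1C=CC(=C(c2ccc(O)cc2)c2c(-c3ccc(O)cc3)ccc(CO)c2C#Cc2ccc(O)cc2)C=C1 | target

## Step count and risk

Total: 13 steps. Longest linear sequence: 11 steps (steps 1–6 and 9–13, from 1).

**Step 11 (proposed new method).**
- What may go wrong: condensation at the hindered, aryl-conjugated carbonyl may be slow; the tertiary, doubly benzylic hydroxyl of 20 may ionise instead of fragmenting; the epoxide may open thermally to a carbonyl ylide before it condenses.
- Fallback (known chemistry only, leaves the indenone detour): it sets out from aldehyde 10. Seyferth–Gilbert homologation with dimethyl (1-diazo-2-oxopropyl)phosphonate and K2CO3 in MeOH should give 2-bromo-3-ethynyl-4'-(methoxymethoxy)-4-[(methoxymethoxy)methyl]biphenyl F1. Sonogashira coupling with 12 (PdCl2(PPh3)2, CuI, Et3N, rt) should take place at the C–I bond of 12, leave the hindered C–Br bond alone, and give 2-bromo-4'-(methoxymethoxy)-4-[(methoxymethoxy)methyl]-3-{[4-(methoxymethoxy)phenyl]ethynyl}biphenyl F2. Bromine–lithium exchange (n-BuLi, THF, –78 °C) would give {4'-(methoxymethoxy)-4-[(methoxymethoxy)methyl]-3-{[4-(methoxymethoxy)phenyl]ethynyl}biphenyl-2-yl}lithium F3. Its addition to bis[4-(methoxymethoxy)phenyl]methanone F4 (from 4,4'-dihydroxybenzophenone, MOMCl and i-Pr2NEt) comes back to the route at carbinol 23, so steps 9 to 12 are bypassed.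

**Step 9 (key step).**
- What may go wrong: the vinylpalladium intermediate may be diverted into C–H palladation of the neighbouring aryl ring or into a second alkyne insertion; insertion at the doubly ortho-substituted C–Br bond may be slow enough for protodebromination to compete.
- Fallback: it sets out from 10 and 16. A reductive carbocyclisation with CoI2(dppe) (5 mol%) and Zn powder in MeCN at 80 °C uses a nucleophilic, low-valent cobalt vinyl species that adds to the aldehyde without a β-hydride elimination step and has no electrophilic C–H palladation channel. It should give 2,3,4-tris[4-(methoxymethoxy)phenyl]-7-[(methoxymethoxy)methyl]-1H-inden-1-ol F5 (racemic). Oxidation with MnO2 in CH2Cl2 comes back to the route at 17.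

**Step 10.**
- What may go wrong: conjugate addition of hydroperoxide at the crowded C3 (flanked by the C4 aryl group) may be slow, and the product may ring-open under light or heat.
- Fallback: it sets out from 17 and avoids the epoxide. Condensation with TsNHNH2 (MeOH, catalytic AcOH, 50 °C) would give the unsaturated N'-{2,3,4-tris[4-(methoxymethoxy)phenyl]-7-[(methoxymethoxy)methyl]-1H-inden-1-ylidene}-4-methylbenzenesulfonohydrazide F6. N-Bromosuccinimide in acetone/water at –10 °C (the oxidative variant of the fragmentation of unsaturated tosylhydrazones) should add water at C3 to reach the same azoalkene 20, and the route is rejoined at 21.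

**Step 3.**
- What may go wrong: metalation may occur at C5 instead of C3 because the C1 aryl group presses the bromine toward C3–H, or the base may attack the methyl ester.
- Fallback: it sets out from 4. Saponification (LiOH, THF/H2O; mild acidification) gives 2-bromo-4'-(methoxymethoxy)biphenyl-4-carboxylic acid F7. Carboxylate-directed lithiation between the carboxylate and bromine with lithium 2,2,6,6-tetramethylpiperidide (2.2 equiv, THF, –50 °C) and an I2 quench give 2-bromo-3-iodo-4'-(methoxymethoxy)biphenyl-4-carboxylic acid F8. Reduction with BH3·THF comes back to the route at 7.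

**Step 13.**
- What may go wrong: the aliphatic methoxymethyl ether may not cleave fully under conditions mild enough for the product; the cation may be trapped by methanol; the electron-rich alkyne may be hydrated by acid.
- Fallback: it sets out from 23 and moves the forcing deprotection to a stage without cation or quinone methide. Ionic hydrogenation (Et3SiH, CF3CO2H, CH2Cl2, 0 °C) followed by HCl in MeOH at 50 °C should give the leuco compound 4,4'-{[4'-hydroxy-4-(hydroxymethyl)-3-[(4-hydroxyphenyl)ethynyl]biphenyl-2-yl]methylene}diphenol F9. Hydride abstraction with DDQ (1 equiv, THF, rt) comes back to the route at 25.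

## Further compounds

F1 | step 11 | 2-bromo-3-ethynyl-4'-(methoxymethoxy)-4-[(methoxymethoxy)methyl]biphenyl | COCOCc1ccc(-c2ccc(OCOC)cc2)c(Br)c1C#C
F2 | step 11 | 2-bromo-4'-(methoxymethoxy)-4-[(methoxymethoxy)methyl]-3-{[4-(methoxymethoxy)phenyl]ethynyl}biphenyl | COCOCc1ccc(-c2ccc(OCOC)cc2)c(Br)c1C#Cc1ccc(OCOC)cc1
F3 | step 11 | {4'-(methoxymethoxy)-4-[(methoxymethoxy)methyl]-3-{[4-(methoxymethoxy)phenyl]ethynyl}biphenyl-2-yl}lithium | COCOCc1ccc(-c2ccc(OCOC)cc2)c([Li])c1C#Cc1ccc(OCOC)cc1
F4 | step 11 | bis[4-(methoxymethoxy)phenyl]methanone | COCOc1ccc(cc1)C(=O)c1ccc(OCOC)cc1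
F5 | step 9 | 2,3,4-tris[4-(methoxymethoxy)phenyl]-7-[(methoxymethoxy)methyl]-1H-inden-1-ol (racemic) | OC1C(c2ccc(OCOC)cc2)=C(c2ccc(OCOC)cc2)c2c(-c3ccc(OCOC)cc3)ccc(COCOC)c12
F6 | step 10 | N'-{2,3,4-tris[4-(methoxymethoxy)phenyl]-7-[(methoxymethoxy)methyl]-1H-inden-1-ylidene}-4-methylbenzenesulfonohydrazide (C=N geometry not defined) | Cc1ccc(cc1)S(=O)(=O)NN=C1C(c2ccc(OCOC)cc2)=C(c2ccc(OCOC)cc2)c2c(-c3ccc(OCOC)cc3)ccc(COCOC)c12
F7 | step 3 | 2-bromo-4'-(methoxymethoxy)biphenyl-4-carboxylic acid | OC(=O)c1ccc(-c2ccc(OCOC)cc2)c(Br)c1
F8 | step 3 | 2-bromo-3-iodo-4'-(methoxymethoxy)biphenyl-4-carboxylic acid | OC(=O)c1ccc(-c2ccc(OCOC)cc2)c(Br)c1I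
F9 | step 13 | 4,4'-{[4'-hydroxy-4-(hydroxymethyl)-3-[(4-hydroxyphenyl)ethynyl]biphenyl-2-yl]methylene}diphenol | OCc1ccc(-c2ccc(O)cc2)c(C(c2ccc(O)cc2)c2ccc(O)cc2)c1C#Cc1ccc(O)cc1
A1 | alternative 1 | methyl 3-{bis[4-(methoxymethoxy)phenyl]methyl}-4-hydroxy-2-{[4-(methoxymethoxy)phenyl]ethynyl}benzoate | COC(=O)c1ccc(O)c(C(c2ccc(OCOC)cc2)c2ccc(OCOC)cc2)c1C#Cc1ccc(OCOC)cc1
A2 | alternative 1 | {[(2Z,4E)-5-methoxy-1,1-bis[4-(methoxymethoxy)phenyl]penta-2,4-dien-3-yl]oxy}trimethylsilane | CO/C=C/C(O[Si](C)(C)C)=C/C(c1ccc(OCOC)cc1)c1ccc(OCOC)cc1
A3 | alternative 1 | methyl 5-[4-(methoxymethoxy)phenyl]penta-2,4-diynoate | COC(=O)C#CC#Cc1ccc(OCOC)cc1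
A4 | alternative 2 | 6-[4-(methoxymethoxy)phenyl]-7-{bis[4-(methoxymethoxy)phenyl](trimethylsilyloxy)methyl}isobenzofuran-1(3H)-one | O=C1OCc2ccc(-c3ccc(OCOC)cc3)c(C(O[Si](C)(C)C)(c3ccc(OCOC)cc3)c3ccc(OCOC)cc3)c12
A5 | alternative 2 | 5-[4-(methoxymethoxy)phenyl]penta-2,4-diyn-1-yl 4,4-bis[4-(methoxymethoxy)phenyl]-4-(trimethylsilyloxy)but-2-ynoate | COCOc1ccc(cc1)C#CC#CCOC(=O)C#CC(O[Si](C)(C)C)(c1ccc(OCOC)cc1)c1ccc(OCOC)cc1
A6 | alternative 3 | {6-chloro-3-[(methoxymethoxy)methyl]-2-{[4-(methoxymethoxy)phenyl]ethynyl}phenyl}[4-(methoxymethoxy)phenyl]methanone | COCOCc1ccc(Cl)c(C(=O)c2ccc(OCOC)cc2)c1C#Cc1ccc(OCOC)cc1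
A7 | alternative 3 | 4-chloro-2-iodo-1-[(methoxymethoxy)methyl]benzene | COCOCc1ccc(Cl)cc1I
A8 | alternative 3 | 4-(methoxymethoxy)benzoic anhydride | COCOc1ccc(cc1)C(=O)OC(=O)c1ccc(OCOC)cc1
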